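Retrosynthetic overview
1. 31 comes from 30 by removal of the C2 levulinate. 30 comes from dihydropyran 29 by ene-type chlorination of C5=C6, which installs C6–Cl and the C5=C16 methylene. No ring is formed after 29.
2. Enabling feature: C8 is the fully substituted atom shared by the pyran and the γ-lactone. It is the β-carbon of the lactone carbonyl C19 and lies 1,5 across the ten-membered carbocycle from the oxygen on C4. The pyran O–C8 bond is therefore a transannular oxa-Michael retron, and the Δ8(17)-butenolide it reveals (C7–O next to C6=C5) is an alkenyl-chromium addition/lactonisation retron at C6–C7.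
3. Key disconnection: 29 ⇒ open iodoalkene/(Z)-4-oxo-enoate 27, which contains only the cyclohexane and the spiro-oxirane. One operation closes carbocycle, lactone and pyran and sets C7, C8 and C17.
4. 27 ⇒ core aldehyde 22 + iodo-enone 9 (syn boron aldol C2–C3; Evans–Tishchenko sets C4 and masks O2). 22 ⇒ enone 15 + furan aldehyde 3 (syn titanium aldol C9–C10; the furan is a latent oxo-enoate). 15 ⇒ catalytic asymmetric Diels–Alder of 11 and 12, which sets C1 and C14; all other centres are relayed from these.
5. Ring order: cyclohexane (step 8) → oxirane (step 21) → ten-membered carbocycle → γ-lactone → pyran (these three in step 22, pyran last).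

Key step: step 22

Remark (numbering): briarane numbers are used. C1 = methyl-bearing quaternary ring carbon, C2–C9 = chain of the ten-membered ring, C10 = ring-fusion CH, C11 = oxirane spiro carbon, C14 = ring CH–O, C15 = methyl on C1, C16 = carbon on C5, C17/C18/C19 = lactone CH, its methyl and C=O, C20 = oxirane CH2. β is the face of C15.
Remark (assumption): the antipode of the Diels–Alder catalyst in step 8 is taken to be the one that gives (1R,2S)-13.

Step 1
Reactants: 1 3,4-dibromofuran
Product: 2 3-bromo-4-methylfuran
Conditions: n-BuLi (1.0 equiv), Et2O, −78 °C; MeI, −78 → −20 °C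
Reagents that add atoms: iodomethane CI
Why: Mono bromine–lithium exchange gives a 3-furyllithium that keeps its position at −78 °C and is methylated by SN2 attack on MeI.

Step 2
Reactants: 2 3-bromo-4-methylfuran
Product: 3 4-methylfuran-3-carbaldehyde
Conditions: n-BuLi, Et2O, −78 °C; DMF; aq. work-up
Reagents that add atoms: N,N-dimethylformamide CN(C)C=O
Why: A second bromine–lithium exchange followed by formylation with DMF (Bouveault aldehyde synthesis) should give the non-enolisable aldehyde.

Step 3
Reactants: 4 prop-2-yn-1-ol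
Product: 5 (Z)-3-iodo-2-methylprop-2-en-1-ol
Conditions: MeMgBr (3 equiv), CuI (cat.), THF, −10 °C → rt; I2, −20 °C
Reagents that add atoms: methylmagnesium bromide C[Mg]Br; iodine II
Why: Alkoxide-directed copper-catalysed anti-carbomagnesiation gives a five-membered magnesacycle whose C–Mg bond is iodinated with retention, which fixes iodine cis to the CH2OH carbon (later C4).

Step 4
Reactants: 5 (Z)-3-iodo-2-methylprop-2-en-1-ol
Product: 6 (Z)-3-iodo-2-methylprop-2-enoic acid
Conditions: TEMPO (cat.), PhI(OAc)2 (2.2 equiv), MeCN–H2O, rt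
Reagents that add atoms: water O
Why: Oxoammonium oxidation through the aldehyde hydrate is near neutral, so the Z-iodoalkene should survive unchanged.

Step 5
Reactants: 6 (Z)-3-iodo-2-methylprop-2-enoic acid
Product: 8 (Z)-1-diazo-4-iodo-3-methylbut-3-en-2-one, via acid chloride 7 (not isolated)
Conditions: (COCl)2, DMF (cat.), CH2Cl2, 0 °C → rt; concentrate; CH2N2, Et3N, Et2O, 0 °C
Reagents that add atoms: oxalyl chloride ClC(=O)C(=O)Cl; diazomethane C=[N+]=[N-]
Why: Acylation of diazomethane (first stage of the Arndt–Eistert sequence, with Et3N as HCl trap) should work because the trisubstituted iodoalkene is a poor dipolarophile.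

Step 6
Reactants: 8 (Z)-1-diazo-4-iodo-3-methylbut-3-en-2-one
Product: 9 (Z)-4-iodo-3-methyl-2-oxobut-3-en-1-yl acetate
Conditions: AcOH, 70 °C
Reagents that add atoms: acetic acid CC(=O)O
Why: Protonation of the diazoketone and displacement of N2 by acetate (formal O–H insertion) delivers the α-acetoxy ketone, which already carries the C3 acetate of the target.

Step 7
Reactants: 10 (E)-but-2-enal
Product: 11 (E)-1-(tert-butyldimethylsilyloxy)buta-1,3-diene
Conditions: TBSOTf, Et3N, Et2O, 0 °C → rt
Reagents that add atoms: tert-butyldimethylsilyl triflate CC(C)(C)[Si](C)(C)OS(=O)(=O)C(F)(F)F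
Why: O-silylation and γ-deprotonation of the enal is the standard entry to the (E)-1-silyloxydiene.

Step 8
Reactants: 11 (E)-1-(tert-butyldimethylsilyloxy)buta-1,3-diene; 12 2-methylprop-2-enal
Product: 13 (1R,2S)-2-(tert-butyldimethylsilyloxy)-1-methylcyclohex-3-ene-1-carbaldehyde (OTBS and CHO cis)
Conditions: proline-derived o-tolyl-oxazaborolidinium triflimide (10 mol %), CH2Cl2, −78 °C
Reagents that add atoms: none
Why: In this catalytic enantioselective Diels–Alder reaction the 1-oxy substituent directs "ortho" regiochemistry, the endo-formyl transition state places O14 cis to C2, and the catalyst shields one face of the enal and so sets C1 and C14 absolutely.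

Step 9
Reactants: 13 Diels–Alder aldehyde
Product: 14 dimethyl acetal of 13
Conditions: HC(OMe)3, PPTS (cat.), MeOH, rt
Reagents that add atoms: trimethyl orthoformate COC(OC)OC
Why: Orthoformate-driven acetalisation masks the non-enolisable C2 aldehyde under acid too weak to cleave the secondary TBS ether.

Step 10
Reactants: 14 dimethyl acetal
Product: 15 4-(tert-butyldimethylsilyloxy)-5-(dimethoxymethyl)-5-methylcyclohex-2-en-1-one (C11 ketone, C12=C13)
Conditions: Rh2(caprolactamate)4 (1 mol %), t-BuOOH, K2CO3, CH2Cl2, rt
Reagents that add atoms: tert-butyl hydroperoxide CC(C)(C)OO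
Why: Dirhodium/t-BuOOH allylic oxidation attacks the only allylic CH2 (C11), because the other allylic position (C14) is a hindered silyloxy methine.

Step 11
Reactants: 15 enone; 3 4-methylfuran-3-carbaldehyde
Product: 16 C9–C10 syn-aldol adduct (C9 branch β on C10, trans to the acetal carbon C2; 9-OH free)
Conditions: LDA, THF, −78 °C; ClTi(Oi-Pr)3, −78 → −40 °C; 3, −78 °C
Reagents that add atoms: none
Why: Kinetic α′-deprotonation gives only the C10 cross-conjugated dienolate; triisopropoxytitanium enolates of cyclic ketones are syn-selective aldol donors (sets C9), and the aldehyde enters C10 anti to the bulky dimethoxymethyl group, which is also the trans-diequatorial, thermodynamically preferred result.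

Step 12
Reactants: 16 syn-aldol adduct
Product: 17 9,14-bis-TBS ether
Conditions: TBSOTf, 2,6-lutidine, CH2Cl2, −78 → 0 °C
Reagents that add atoms: tert-butyldimethylsilyl triflate CC(C)(C)[Si](C)(C)OS(=O)(=O)C(F)(F)F
Why: Triflate silylation under non-nucleophilic base caps the hindered carbinol before retro-aldol or dehydration can occur.

Step 13
Reactants: 17 bis-TBS enone
Product: 18 saturated C11 ketone
Conditions: H2 (1 atm), RhCl(PPh3)3 (10 mol %), benzene, rt
Reagents that add atoms: none
Why: Homogeneous rhodium hydrogenation reduces the cis-disubstituted C12=C13 bond and leaves the aromatic furan and the C9–O bond untouched.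

Step 14
Reactants: 18 C11 ketone
Product: 19 C11=C20 exocyclic alkene
Conditions: Ph3PCH3Br, KOt-Bu, THF, 0 °C → rt
Reagents that add atoms: methyltriphenylphosphonium bromide C[P+](c1ccccc1)(c1ccccc1)c1ccccc1.[Br-]
Why: In this Wittig methylenation C10 already has its more stable equatorial configuration, and silyloxide is a poor leaving group for β-elimination.

Step 15
Reactants: 19 bis-TBS alkene
Product: 20 9,14-diol
Conditions: TBAF (4 equiv), THF, 40 °C
Reagents that add atoms: none
Why: Fluoride desilylation is safe at this stage because no ketone, ester or epoxide is present and the acetal is base-stable.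

Step 16
Reactants: 20 9,14-diol
Product: 21 9,14-diacetate
Conditions: Ac2O, Et3N, DMAP, CH2Cl2, rt
Reagents that add atoms: acetic anhydride CC(=O)OC(C)=O
Why: DMAP-catalysed acetylation installs two of the three acetates of the target once all strongly basic and nucleophilic steps are over.

Step 17
Reactants: 21 diacetate acetal
Product: 22 core aldehyde (C2 = CHO)
Conditions: PPTS, acetone–H2O (10:1), 45 °C
Reagents that add atoms: water O
Why: Mild acetal hydrolysis frees the aldehyde only after O9 is acetylated, so no five-membered lactol can form, and the acid is too weak to move the exocyclic alkene.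

Step 18
Reactants: 9 (Z)-4-iodo-3-methyl-2-oxobut-3-en-1-yl acetate; 22 core aldehyde
Product: 23 2,3-syn aldol adduct (2-OH, 3-OAc, C4 ketone, Z-iodoalkene)
Conditions: 9, Bu2BOTf, i-Pr2NEt, CH2Cl2, −78 → 0 °C; 22, −78 → −20 °C; pH 7 buffer, MeOH, H2O2, 0 °C
Reagents that add atoms: none
Why: In this boron aldol reaction the (Z)-enol borinate reacts through a closed chair transition state to give the 2,3-syn relation, and the aldehyde face is set by Felkin-type attack anti to the C1–C10 bond (methyl as the small group), which coincides with the 1,3-anti preference exerted by the C14 oxygen.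

Step 19
Reactants: 23 β-hydroxy ketone
Product: 24 2-O-levulinate, 4-OH (2,4-anti)
Conditions: SmI2 (30 mol %) pre-stirred with 4-oxopentanal until decolourised, then 23, THF, −10 °C
Reagents that add atoms: 4-oxopentanal CC(=O)CCC=O
Why: In the Evans–Tishchenko reduction the samarium-bound hemiacetal on O2 delivers its hydride intramolecularly to C4 (1,3-anti), which sets C4, leaves O4 free and esterifies only O2; pre-forming Sm(III) avoids reductive loss of the α-acetoxy group.

Step 20
Reactants: 24 furan/iodoalkene
Product: 26 methyl (Z)-4-oxo-enoate (C7 = CHO cis to C19 ester), via hydroxybutenolide 25 (not isolated)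
Conditions: O2, hν, tetraphenylporphyrin (cat.), i-Pr2NEt, CH2Cl2, −78 °C; then CH2N2, Et2O, 0 °C
Reagents that add atoms: dioxygen O=O; diazomethane C=[N+]=[N-]
Why: Singlet-oxygen [4+2] addition to the furan is far faster than ene reaction of the alkenes; the hindered base removes the endoperoxide proton next to the methyl group (Kornblum–DeLaMare type), so C19 becomes the carbonyl, and diazomethane esterifies the ring-opened acid tautomer.

Step 21
Reactants: 26 oxo-enoate with C11=C20
Product: 27 11,20-α-epoxide (O α, C20 β)
Conditions: m-CPBA (1.1 equiv), NaHCO3, CH2Cl2, 0 °C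
Reagents that add atoms: 3-chloroperbenzoic acid OOC(=O)c1cccc(Cl)c1
Why: The Prilezhaev epoxidation takes the only electron-rich alkene (the enoate and iodoalkene are deactivated) and attacks from the α face, because the axial C15 methyl blocks the β face 1,3-diaxially (sets C11).

Step 22
Reactants: 27 open iodoalkene/oxo-enoate epoxide
Product: 29 pentacyclic dihydropyran (4,8-ether, C5=C6, C16 methyl, 2-O-levulinate), via macrocyclic butenolide 28 (not isolated)
Conditions: CrCl2 (12 equiv), NiCl2 (2 mol %), degassed DMSO–THF, 2 mM (slow addition), rt; then DBU (excess) to the same flask, rt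
Reagents that add atoms: none
Why: Proposed new method: Ni(0) inserts into the only C(sp2)–I bond and transmetallation gives the (Z)-alkenylchromium(III) at C6, which adds to the C7 aldehyde (Nozaki–Hiyama–Kishi closure of the ten-membered carbocycle; ketone, esters and oxirane are inert to organochromium); the C7 alkoxide, held cis to the C19 ester by the Z C8=C17 bond, lactonises at once (5-exo-trig acyl substitution, loss of methoxide) to 28, and DBU then lets the C4 hydroxyl add across the ring to C8 (6-exo-trig transannular oxa-Michael), after which the lactone enolate is protonated at C17. The closest known reaction types are NHK macrocyclisations of iodoalkene-aldehydes to 9–12-membered carbocycles, alkenylchromium addition/lactonisation routes to butenolides, and base-induced transannular oxa-Michael additions onto butenolides of macrocyclic terpenoids; their union in one flask on a tetrasubstituted butenolide is new. C8: the C5=C6–C7 tether lets O4 reach only the butenolide face that carries C6, so the pyran/lactone fusion must be cis, and only the isomer with C3 and C9 on the same pyran face can span the five-carbon C3–C2–C1–C10–C9 bridge, so C8 is relayed from C4. C7: whichever epimer the addition gives, DBU exchanges the γ-proton of 28, so both epimers funnel into the one that can cyclise. C17: reversible protonation places the methyl trans to the bulky C9 branch (cis to the ether oxygen), which is the more stable epimer. The step needs O4 rather than O2 as nucleophile (both could form a six-membered ring with C8), which the C2 levulinate from step 19 secures, and ring closure rather than oligomerisation, which high dilution and the gauche trans-diequatorial arms on the cyclohexane secure.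

Step 23
Reactants: 29 dihydropyran
Product: 30 6α-chloro-5(16)-ene (2-O-levulinate of the target)
Conditions: Ca(OCl)2, CO2 (dry ice), CH2Cl2–H2O, 0 °C
Reagents that add atoms: calcium hypochlorite [Ca+2].[O-]Cl.[O-]Cl
Why: In this ene-type chlorination with HOCl, Cl+ adds to the less substituted C6 from the convex face (the other face lies under the C3–C9 bridge) and the proton is lost from C16, since loss from bridgehead C4 is geometrically excluded; this sets C6 and the exocyclic methylene at near-neutral pH.

Step 24
Reactants: 30 2-O-levulinate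
Product: 31 target CNP0270816.1
Conditions: H2NNH2·AcOH, CH2Cl2–MeOH, 0 °C → rt
Reagents that add atoms: none
Why: Hydrazone formation at the remote levulinate ketone and cyclisation onto its ester releases the C2 hydroxyl, while acetates, lactone, oxirane and the hindered chloride should not react with buffered hydrazine.

Compound list
1 | 3,4-dibromofuran | Brc1cocc1Br | starting material
2 | 3-bromo-4-methylfuran | Cc1cocc1Br | intermediate
3 | 4-methylfuran-3-carbaldehyde | Cc1cocc1C=O | intermediate
4 | prop-2-yn-1-ol | C#CCO | starting material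
5 | (Z)-3-iodo-2-methylprop-2-en-1-ol | OC/C(C)=C\I | intermediate
6 | (Z)-3-iodo-2-methylprop-2-enoic acid | OC(=O)/C(C)=C\I | intermediate
7 | (Z)-3-iodo-2-methylprop-2-enoyl chloride | ClC(=O)/C(C)=C\I | intermediate
8 | (Z)-1-diazo-4-iodo-3-methylbut-3-en-2-one | [N-]=[N+]=CC(=O)/C(C)=C\I | intermediate
9 | (Z)-4-iodo-3-methyl-2-oxobut-3-en-1-yl acetate | CC(=O)OCC(=O)/C(C)=C\I | intermediate
10 | (E)-but-2-enal | C/C=C/C=O | starting material
11 | (E)-1-(tert-butyldimethylsilyloxy)buta-1,3-diene | C=C/C=C/O[Si](C)(C)C(C)(C)C | intermediate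
12 | 2-methylprop-2-enal | C=C(C)C=O | starting material
13 | (1R,2S)-2-(tert-butyldimethylsilyloxy)-1-methylcyclohex-3-ene-1-carbaldehyde | C1CC=C[C@H](O[Si](C)(C)C(C)(C)C)[C@]1(C)C=O | intermediate
14 | dimethyl acetal of 13 | C1CC=C[C@H](O[Si](C)(C)C(C)(C)C)[C@]1(C)C(OC)OC | intermediate
15 | C11 enone (4-silyloxy-5-dimethoxymethyl-5-methylcyclohex-2-enone) | C1C(=O)C=C[C@H](O[Si](C)(C)C(C)(C)C)[C@]1(C)C(OC)OC | intermediate
16 | C9–C10 syn-aldol adduct, 9-OH | Cc1cocc1[C@@H](O)[C@H]2C(=O)C=C[C@H](O[Si](C)(C)C(C)(C)C)[C@]2(C)C(OC)OC | intermediate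
17 | 9,14-bis-TBS enone | Cc1cocc1[C@@H](O[Si](C)(C)C(C)(C)C)[C@H]2C(=O)C=C[C@H](O[Si](C)(C)C(C)(C)C)[C@]2(C)C(OC)OC | intermediate
18 | saturated C11 ketone | Cc1cocc1[C@@H](O[Si](C)(C)C(C)(C)C)[C@H]2C(=O)CC[C@H](O[Si](C)(C)C(C)(C)C)[C@]2(C)C(OC)OC | intermediate
19 | C11=C20 alkene, bis-TBS | Cc1cocc1[C@@H](O[Si](C)(C)C(C)(C)C)[C@H]2C(=C)CC[C@H](O[Si](C)(C)C(C)(C)C)[C@]2(C)C(OC)OC | intermediate
20 | 9,14-diol | Cc1cocc1[C@@H](O)[C@H]2C(=C)CC[C@H](O)[C@]2(C)C(OC)OC | intermediate
21 | 9,14-diacetate acetal | Cc1cocc1[C@@H](OC(C)=O)[C@H]2C(=C)CC[C@H](OC(C)=O)[C@]2(C)C(OC)OC | intermediate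
22 | core aldehyde | Cc1cocc1[C@@H](OC(C)=O)[C@H]2C(=C)CC[C@H](OC(C)=O)[C@]2(C)C=O | intermediate
23 | 2,3-syn aldol adduct (C4 ketone) | Cc1cocc1[C@@H](OC(C)=O)[C@H]2C(=C)CC[C@H](OC(C)=O)[C@]2(C)[C@@H](O)[C@H](OC(C)=O)C(=O)/C(C)=C\I | intermediate
24 | 2-O-levulinate, 4-OH (2,4-anti) | Cc1cocc1[C@@H](OC(C)=O)[C@H]2C(=C)CC[C@H](OC(C)=O)[C@]2(C)[C@@H](OC(=O)CCC(C)=O)[C@H](OC(C)=O)[C@H](O)/C(C)=C\I | intermediate
25 | γ-hydroxybutenolide (C7 hemiacetal, both epimers) | CC1=C(C(O)OC1=O)[C@@H](OC(C)=O)[C@H]2C(=C)CC[C@H](OC(C)=O)[C@]2(C)[C@@H](OC(=O)CCC(C)=O)[C@H](OC(C)=O)[C@H](O)/C(C)=C\I | intermediate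
26 | methyl (Z)-4-oxo-enoate | COC(=O)/C(C)=C(\C=O)[C@@H](OC(C)=O)[C@H]1C(=C)CC[C@H](OC(C)=O)[C@]1(C)[C@@H](OC(=O)CCC(C)=O)[C@H](OC(C)=O)[C@H](O)/C(C)=C\I | intermediate
27 | 11,20-α-epoxide of 26 (key-step precursor) | COC(=O)/C(C)=C(\C=O)[C@@H](OC(C)=O)[C@H]1[C@]2(CC[C@H](OC(C)=O)[C@]1(C)[C@@H](OC(=O)CCC(C)=O)[C@H](OC(C)=O)[C@H](O)/C(C)=C\I)CO2 | intermediate
28 | macrocyclic Δ8(17)-butenolide, 4-OH, (5Z) (productive C7 epimer drawn) | C/C1=C/[C@@H]2OC(=O)C(C)=C2[C@@H](OC(C)=O)[C@H]3[C@]4(CC[C@H](OC(C)=O)[C@]3(C)[C@@H](OC(=O)CCC(C)=O)[C@H](OC(C)=O)[C@@H]1O)CO4 | intermediate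
29 | pentacyclic 4,8-ether dihydropyran | CC1[C@H]2O[C@]3([C@@H](C)C(=O)O[C@H]3C=1)[C@@H](OC(C)=O)[C@H]1[C@]3(CC[C@H](OC(C)=O)[C@]1(C)[C@@H](OC(=O)CCC(C)=O)[C@@H]2OC(C)=O)CO3 | intermediate
30 | 2-O-levulinate of the target | C=C1[C@H]2O[C@]3([C@@H](C)C(=O)O[C@H]3[C@H]1Cl)[C@@H](OC(C)=O)[C@H]1[C@]3(CC[C@H](OC(C)=O)[C@]1(C)[C@@H](OC(=O)CCC(C)=O)[C@@H]2OC(C)=O)CO3 | intermediate
31 | CNP0270816.1 | C=C1[C@H]2O[C@]3([C@@H](C)C(=O)O[C@H]3[C@H]1Cl)[C@@H](OC(C)=O)[C@H]1[C@]3(CC[C@H](OC(C)=O)[C@]1(C)[C@@H](O)[C@@H]2OC(C)=O)CO3 | target

Total step count: 24. Longest linear sequence: 18 (steps 7–24).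

Steps most likely to fail
1. Step 22 (bears the label).
   - Several processes could divert the cascade: oligomerisation, electron transfer from Cr(II) to the oxo-enoate, base-induced γ-deprotonation with migration of the C5=C6 bond into conjugation, acyl shift from O3 to O4, or reversal of the conjugate addition.
   - The fallback uses known chemistry, splits the cascade into two protecting-group-gated stages, sets out from 27 and returns at 29.
   - The C4 hydroxyl of 27 is silylated (TESCl, imidazole, DMF) to give the triethylsilyl ether F1.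
   - The Nozaki–Hiyama–Kishi macrocyclisation/lactonisation is then run alone (CrCl2, cat. NiCl2, DMSO–THF, high dilution, aqueous serinate work-up), and the macrocyclic butenolide silyl ether F2 is isolated.
   - TBAF in THF at −20 °C then frees the C4 alkoxide without chromium salts or amidine. The alkoxide adds to C8 in the established desilylation/oxa-Michael manner, and an AcOH quench gives 29.
2. Step 18.
   - Steric shielding of the neopentyl aldehyde may stall the closed transition state, or facial selectivity may erode.
   - The fallback sets out from 9 and 22 and returns at 23.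
   - 9 is converted with TMSOTf/Et3N into the (Z)-enol silane F3.
   - F3 is added to 22 with BF3·OEt2 at −78 °C (Mukaiyama aldol). The open transition state is less demanding sterically and is governed by the polar 1,3-anti induction of the C14 oxygen. Aqueous work-up removes silicon and gives 23.
3. Step 23.
   - The alkene is flanked by two C–O bonds, so it may react slowly, show poor facial selectivity, or allow opening of the oxirane to compete.
   - The fallback sets out from 29 and returns at 30.
   - SeO2 (cat.)/t-BuOOH hydroxylates the only allylic methyl group to give the primary allylic alcohol F4.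
   - SOCl2 in Et2O, with 1,2-epoxybutane as acid trap, forms the chlorosulfite. This collapses by SNi′ and delivers chloride to C6 on the open face with shift of the double bond to C5=C16, giving 30.

Further compounds
F1 | step 22 | 4-O-triethylsilyl ether of 27 | COC(=O)/C(C)=C(\C=O)[C@@H](OC(C)=O)[C@H]1[C@]2(CC[C@H](OC(C)=O)[C@]1(C)[C@@H](OC(=O)CCC(C)=O)[C@H](OC(C)=O)[C@H](O[Si](CC)(CC)CC)/C(C)=C\I)CO2
F2 | step 22 | 4-O-triethylsilyl ether of macrocyclic butenolide 28 | C/C1=C/[C@@H]2OC(=O)C(C)=C2[C@@H](OC(C)=O)[C@H]3[C@]4(CC[C@H](OC(C)=O)[C@]3(C)[C@@H](OC(=O)CCC(C)=O)[C@H](OC(C)=O)[C@@H]1O[Si](CC)(CC)CC)CO4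
F3 | step 18 | (Z)-trimethylsilyl enol ether of 9 | CC(=O)O/C=C(O[Si](C)(C)C)/C(C)=C\I
F4 | step 23 | 16-hydroxy derivative of 29 | OCC1[C@H]2O[C@]3([C@@H](C)C(=O)O[C@H]3C=1)[C@@H](OC(C)=O)[C@H]1[C@]3(CC[C@H](OC(C)=O)[C@]1(C)[C@@H](OC(=O)CCC(C)=O)[C@@H]2OC(C)=O)CO3
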